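**Retrosynthetic overview**
- Feature: in the oxygenated ring of the stilbene, the methoxy oxygen O3 lies between C2 and C4, the two carbons that carry the prenyl CH2 groups; C6 (para to O3) is CH and O5 is a free hydroxyl. The target has no ring to close and no stereocentre apart from the E alkene.
- O5–H from O5–Si and O3–CH3 from O3–H: late methylation of the only free phenol, then fluoride desilylation.
- Key disconnection: C2–CH2 and C4–CH2, both formed by ortho C-alkylation of the one sodium phenoxide (at O3) with prenyl bromide.
- O5–Si: monosilylation of pinosylvin, which already holds the E-stilbene; no ring is formed anywhere in the route.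

Key step: step 2

Assumption: pinosylvin is bought as such; the first prenyl group may enter at either ortho carbon of the phenoxide, and both monoprenyl phenols lead on to the same diprenyl product.

**Step 1**
Reactants: 1 pinosylvin [(E)-3,5-dihydroxystilbene]; 2 chlorotriisopropylsilane
Product: 3 (E)-3-hydroxy-5-(triisopropylsilyloxy)stilbene
Conditions: iPr3SiCl (1.0 equiv), imidazole (2 equiv), DMF, 0 °C to rt
Reagents that add atoms: chlorotriisopropylsilane, CC(C)[Si](Cl)(C(C)C)C(C)C
Why: Imidazole-mediated silyl ether formation with one equivalent of the bulky chloride on the symmetric diol, whose two hydroxyls are equivalent, should give a statistical mixture from which the single possible monoether is separated by chromatography while recovered diol and bis-ether are recycled.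

**Step 2**
Reactants: 3 (E)-3-hydroxy-5-(triisopropylsilyloxy)stilbene; 4 prenyl bromide (1-bromo-3-methylbut-2-ene)
Product: 8 (E)-3-hydroxy-2,4-bis(3-methylbut-2-enyl)-5-(triisopropylsilyloxy)stilbene, via sodium 3-[(E)-2-phenylethenyl]-5-(triisopropylsilyloxy)phenoxide 5 (not isolated), via (E)-3-hydroxy-2-(3-methylbut-2-enyl)-5-(triisopropylsilyloxy)stilbene 6 (not isolated), via (E)-3-hydroxy-4-(3-methylbut-2-enyl)-5-(triisopropylsilyloxy)stilbene 7 (not isolated)
Conditions: NaH (2.2 equiv), toluene, 0 °C to rt; then prenyl bromide (2.2 equiv) added slowly, rt to 50 °C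
Reagents that add atoms: prenyl bromide, CC(C)=CCBr
Why: In toluene the sodium phenoxide 5 is an aggregated contact ion pair whose oxygen is masked by sodium, so an ortho ring carbon attacks the primary carbon of prenyl bromide (SN2) through a six-membered array in which sodium assists loss of bromide, and the first-formed keto tautomer rearomatises to phenol 6 or 7. The second equivalent of NaH regenerates a phenoxide whose one remaining ortho carbon reacts in the same way, so both monoprenyl phenols converge on 8 with new C2–CH2 and C4–CH2 bonds. The closest known reaction type is the ortho C-alkylation of alkali-metal phenoxides with allylic halides in non-polar media, the standard laboratory ortho-prenylation of phenols. No ring is closed and no stereocentre is formed, and the E double bond of the stilbene and the prenyl double bonds are not touched. The step needs carbon over oxygen alkylation, ortho over para (C6) attack, attack at the CH2 end of the allylic bromide and a stop after two alkylations; the first two rest on the non-coordinating solvent and the sodium counter-ion, the third on the unhindered primary carbon, the fourth on the limited charge of bromide. In the substrate the silyl ether at O5 leaves O3 as the only oxygen able to form a phenoxide, so its ortho carbons are exactly C2 and C4 while C6 lies para and out of reach of the ion pair; the silyl group flanks C4 as much as C6 and therefore does not decide the site, although it can turn towards C6 when C4 reacts, and C4 is expected to be the slower position.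

**Step 3**
Reactants: 8 (E)-3-hydroxy-2,4-bis(3-methylbut-2-enyl)-5-(triisopropylsilyloxy)stilbene; 9 iodomethane
Product: 10 (E)-3-methoxy-2,4-bis(3-methylbut-2-enyl)-5-(triisopropylsilyloxy)stilbene
Conditions: MeI (3 equiv), K2CO3 (2 equiv), acetone, 50 °C
Reagents that add atoms: iodomethane, CI
Why: Williamson ether synthesis on the only free phenol: although O3 is flanked by two CH2 groups, its potassium phenoxide should still attack the small electrophile MeI, and the aryl triisopropylsilyl ether, the E-stilbene and the prenyl groups are inert to anhydrous K2CO3 in acetone.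

**Step 4**
Reactants: 10 (E)-3-methoxy-2,4-bis(3-methylbut-2-enyl)-5-(triisopropylsilyloxy)stilbene
Product: 11 chiricanine C [(E)-5-hydroxy-3-methoxy-2,4-bis(3-methylbut-2-enyl)stilbene]
Conditions: Bu4NF (1.2 equiv), AcOH (1.2 equiv), THF, 0 °C
Reagents that add atoms: none
Why: Fluoride-induced cleavage of the aryl silyl ether, driven by the strong Si–F bond and the good phenoxide leaving group; the AcOH buffer protonates the electron-rich phenoxide at once, which limits air oxidation, and is too weak an acid to add the O5 hydroxyl across the neighbouring C4 prenyl double bond to a chroman.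

**Compound list**
1 | pinosylvin [(E)-3,5-dihydroxystilbene] | Oc1cc(O)cc(/C=C/c2ccccc2)c1 | starting material
2 | chlorotriisopropylsilane | CC(C)[Si](Cl)(C(C)C)C(C)C | starting material
3 | (E)-3-hydroxy-5-(triisopropylsilyloxy)stilbene | CC(C)[Si](C(C)C)(C(C)C)Oc1cc(O)cc(/C=C/c2ccccc2)c1 | intermediate
4 | prenyl bromide (1-bromo-3-methylbut-2-ene) | CC(C)=CCBr | starting material
5 | sodium 3-[(E)-2-phenylethenyl]-5-(triisopropylsilyloxy)phenoxide | CC(C)[Si](C(C)C)(C(C)C)Oc1cc([O-])cc(/C=C/c2ccccc2)c1.[Na+] | intermediate
6 | (E)-3-hydroxy-2-(3-methylbut-2-enyl)-5-(triisopropylsilyloxy)stilbene | CC(C)[Si](C(C)C)(C(C)C)Oc1cc(O)c(CC=C(C)C)c(/C=C/c2ccccc2)c1 | intermediate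
7 | (E)-3-hydroxy-4-(3-methylbut-2-enyl)-5-(triisopropylsilyloxy)stilbene | CC(C)[Si](C(C)C)(C(C)C)Oc1cc(/C=C/c2ccccc2)cc(O)c1CC=C(C)C | intermediate
8 | (E)-3-hydroxy-2,4-bis(3-methylbut-2-enyl)-5-(triisopropylsilyloxy)stilbene | CC(C)[Si](C(C)C)(C(C)C)Oc1cc(/C=C/c2ccccc2)c(CC=C(C)C)c(O)c1CC=C(C)C | intermediate
9 | iodomethane | CI | starting material
10 | (E)-3-methoxy-2,4-bis(3-methylbut-2-enyl)-5-(triisopropylsilyloxy)stilbene | COc1c(CC=C(C)C)c(/C=C/c2ccccc2)cc(O[Si](C(C)C)(C(C)C)C(C)C)c1CC=C(C)C | intermediate
11 | chiricanine C | COc1c(CC=C(C)C)c(O)cc(/C=C/c2ccccc2)c1CC=C(C)C | target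

Total step count: 4. Longest linear sequence: 4 steps (1 → 3 → 8 → 10 → 11).

**Steps most likely to fail**

Step 2. Carbon alkylation may lose out to O-alkylation or to para attack at C6. The second alkylation may stall at the crowded C4 between the phenoxide and the silyl ether. A third alkylation may dearomatise the ring, or silyl groups may be exchanged between phenoxides. The fallback delivers both prenyl groups by sigmatropic shifts that can only reach an ortho carbon. It sets out from 3: O-alkylation with tert-butyl 2-methylbut-3-en-2-yl carbonate (C=CC(C)(C)OC(=O)OC(C)(C)C) and catalytic Pd(PPh3)4 in THF at 0 °C, a branched-selective Tsuji–Trost etherification, would give (E)-3-(2-methylbut-3-en-2-yloxy)-5-(triisopropylsilyloxy)stilbene F1. Heating in toluene or N,N-diethylaniline at 110–140 °C should bring about the aromatic Claisen rearrangement to the monoprenyl phenol 6, accompanied by some 7. A second etherification of this material would give (E)-3-(2-methylbut-3-en-2-yloxy)-2-(3-methylbut-2-enyl)-5-(triisopropylsilyloxy)stilbene F2 and its isomer (E)-3-(2-methylbut-3-en-2-yloxy)-4-(3-methylbut-2-enyl)-5-(triisopropylsilyloxy)stilbene F3. A second Claisen rearrangement into the one ortho position still open would carry both to 8, where the route is rejoined.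

Step 3. Alkylation of the doubly flanked phenoxide may be slow, and during that time the carbonate base may remove or transfer the silyl group, so that O5 is methylated as well. The fallback forms the ether without any phenoxide: from 8, Mitsunobu etherification with methanol, PPh3 and diisopropyl azodicarboxylate in THF at 0 °C to rt should lead directly to 10. This fallback makes no new compound (F0).

Step 1. The second silylation may not be slower than the first, so that conversion ends mainly in diol and bis-ether and the separation becomes wasteful. The fallback reverses the order of events: 1 would be silylated exhaustively with excess 2 (imidazole, DMF) to (E)-3,5-bis(triisopropylsilyloxy)stilbene F4. One silyl group would then be removed with Bu4NF (1.0 equiv) in THF at −40 °C, followed by an AcOH quench. The phenoxide formed by the first cleavage makes the ring a poorer leaving group for the second silicon, so cleavage should slow after one group, and the route is rejoined at 3.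

**Further compounds**
F1 | step 2 | (E)-3-(2-methylbut-3-en-2-yloxy)-5-(triisopropylsilyloxy)stilbene | C=CC(C)(C)Oc1cc(O[Si](C(C)C)(C(C)C)C(C)C)cc(/C=C/c2ccccc2)c1
F2 | step 2 | (E)-3-(2-methylbut-3-en-2-yloxy)-2-(3-methylbut-2-enyl)-5-(triisopropylsilyloxy)stilbene | C=CC(C)(C)Oc1cc(O[Si](C(C)C)(C(C)C)C(C)C)cc(/C=C/c2ccccc2)c1CC=C(C)C
F3 | step 2 | (E)-3-(2-methylbut-3-en-2-yloxy)-4-(3-methylbut-2-enyl)-5-(triisopropylsilyloxy)stilbene | C=CC(C)(C)Oc1cc(/C=C/c2ccccc2)cc(O[Si](C(C)C)(C(C)C)C(C)C)c1CC=C(C)C
F0 | step 3 | none | none
F4 | step 1 | (E)-3,5-bis(triisopropylsilyloxy)stilbene | CC(C)[Si](C(C)C)(C(C)C)Oc1cc(O[Si](C(C)C)(C(C)C)C(C)C)cc(/C=C/c2ccccc2)c1
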